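**Retrosynthetic overview**

1. Ring formation happens once: the bought ten-membered ring of germacrone (1) is closed across C5–C10, so rings A and B form together. In the same flask the eudesmane (2) goes on by 1,2-H and 1,2-Me shifts to the eremophilane dehydrofukinone (3).
2. C7=C11 disconnection: ozonolysis of 3 removes the C3 unit as acetone and leaves the trinor diosphenol (4).
3. Ring-A oxidation: Δ1 through the silyl dienol ether (5) and Saegusa oxidation (6); C3–O by allylic hydroxylation (7, deliberately the C3 epimer).
4. Side chain: butanal (8) → α-hydroxymethylation (9, 10) → vinylogous HWE with phosphonocrotonic acid (11) → acid (12).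
5. C3–O ester disconnection: Mitsunobu inversion joins 7 and 12 (13); global desilylation gives Septeremophilane E (14).

Locants are eremophilane/eudesmane locants: C3 = ester carbon, C4 = CHMe, C5 = quaternary C–Me, C8 = ketone carbon, C10 = ring-fusion sp2 carbon. The target is (3S,4R,5S), with 3-O, 4-Me and 5-Me all cis.

Assumption: germacrone is bought in bulk (main crystalline constituent of zdravets and zedoary oils), and the antipode of the chiral acid that gives the (10R) cyclisation product is picked by testing both antipodes.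

**Route**

Step 1
Reactants: 1 germacrone
Product: 3 (4aR,5S)-dehydrofukinone, via eudesmadienone 2 (not isolated)
Conditions: chiral IDPi Brønsted acid (5 mol%), HFIP/CH2Cl2, −40 °C; then TfOH (10 mol%), −40 → 23 °C
Reagents that add atoms: none
Why: Proposed new method: protonation of C1 inside the chiral ion pair closes C5–C10 across the ring (the known acid cyclisation of germacrone to eudesmadienones) and fixes C10 as R, then under the stronger non-nucleophilic acid the Δ3/Δ4/Δ4(15) olefins re-ionise, H-5 moves to C4 (or Δ4 is protonated at C4 anti to the axial methyl), the axial C10 methyl migrates suprafacially to C5 with push from the C8 enol (vinylogous semipinacol) and loss of H-9 gives the enone, the one exit that cannot re-protonate at carbon, so the olefin mixture should drain to the cis-4,5-dimethyl eremophilane; closest known reaction types are the acid transannular cyclisation of germacranes, chiral-acid proton-initiated polyene cyclisation and the epoxide- or 5α-leaving-group-triggered (Westphalen-type) eudesmane→eremophilane methyl shift.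

Step 2
Reactants: 3 (4aR,5S)-dehydrofukinone
Product: 4 trinor diosphenol
Conditions: O3, CH2Cl2/MeOH, −78 °C (Sudan Red 7B end point); then Me2S, −78 → 23 °C
Reagents that add atoms: ozone, [O-][O+]=O
Why: Ozonolysis with reductive work-up: the tetrasubstituted isopropylidene is the most electron-rich olefin (pulegone gives its diosphenol the same way), and the resulting 7,8-dione can enolise only toward C6, giving the cross-conjugated diosphenol with C4 and C5 untouched.

Step 3
Reactants: 4 trinor diosphenol
Product: 6 silyl trienone, via bis-silyl dienol ether 5 (not isolated)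
Conditions: TBSOTf (2.3 equiv), Et3N (3.5 equiv), CH2Cl2, 0 °C; volatiles removed; Pd(OAc)2 (1.1 equiv), MeCN, 23 °C
Reagents that add atoms: TBSOTf, CC(C)(C)[Si](C)(C)OS(=O)(=O)C(F)(F)F
Why: Soft enolisation silylates the diosphenol OH and converts the dienone into its extended silyl dienol ether by loss of the only available γ-hydrogen (at C1; C5 and C7 carry none), and Saegusa–Ito oxidation then places Pd on C1 where the only β-hydrogens are on C2, so the Δ1 olefin forms while the 7-O-silyl enol ether (no β-H at C5) stays as protecting group; no stereocentre is touched.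

Step 4
Reactants: 6 silyl trienone
Product: 7 3α-allylic alcohol
Conditions: SeO2 (0.5 equiv), t-BuOOH (3 equiv, decane), CH2Cl2, 0 → 35 °C
Reagents that add atoms: tert-butyl hydroperoxide, CC(C)(C)OO (oxygen delivered through selenium dioxide, O=[Se]=O)
Why: Riley–Sharpless allylic hydroxylation: the ene reaction at C1=C2 can only take a hydrogen from C3 (compare C4 oxidation of β-ionone) and the [2,3] shift returns the double bond to C1=C2, both events being expected on the face anti to the cis 4-Me/5-Me pair, so the 3α (3R) alcohol, the C3 epimer of the natural one, should form and is inverted in step 7.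

Step 5
Reactants: 8 butanal
Product: 10 silyloxy aldehyde, via hydroxy aldehyde 9 (not isolated)
Conditions: (R)-α,α-diphenylprolinol TMS ether (10 mol%), 37% aq. HCHO (3 equiv), pH 7 phosphate buffer, toluene, 23 °C; organic phase dried, then TBSCl, imidazole, 0 °C
Reagents that add atoms: formaldehyde, C=O; TBSCl, CC(C)(C)[Si](C)(C)Cl
Why: Enamine-catalysed cross-aldol with formaldehyde (organocatalytic α-hydroxymethylation): the diarylprolinol silyl ether shields one face of the E-enamine so that the (R)-catalyst should give the (S)-aldehyde, and immediate silylation stops dimerisation and dehydration.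

Step 6
Reactants: 10 silyloxy aldehyde; 11 (E)-4-(diethoxyphosphoryl)but-2-enoic acid
Product: 12 (2E,4E,6R)-dienoic acid
Conditions: 11, LDA (2.1 equiv), THF, −78 °C; then 10, −78 → 0 °C; aq. HCl work-up (pH 3)
Reagents that add atoms: none
Why: Vinylogous Horner–Wadsworth–Emmons olefination with the phosphonocrotonic acid dianion gives the (2E,4E)-dienoic acid directly (as in retinoic acid syntheses), and at −78 °C the α-stereocentre of the Roche-type aldehyde is not epimerised.

Step 7
Reactants: 7 3α-allylic alcohol; 12 (2E,4E,6R)-dienoic acid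
Product: 13 bis-TBS ester
Conditions: PPh3 (2 equiv), DIAD (2 equiv), 12 (1.5 equiv), toluene, 0 → 23 °C
Reagents that add atoms: none
Why: Mitsunobu esterification: the carboxylate displaces the C3 oxyphosphonium in an SN2 step with inversion (3R → 3S), giving the all-cis C3/C4/C5 triad, while SN2′ attack at C1 would break the trienone conjugation and the silylated enol cannot compete as a pronucleophile.

Step 8
Reactants: 13 bis-TBS ester
Product: 14 Septeremophilane E
Conditions: HF·pyridine, pyridine/THF, 0 → 23 °C
Reagents that add atoms: none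
Why: Fluoride-mediated desilylation under mildly acidic, non-basic conditions cleaves the primary TBS ether and the silyl enol ether together without ε-deprotonation at C3 or ester cleavage, and the 1,2-dione unit stays in its stable diosphenol form.

**Compound list**

1 | germacrone, (3E,7E)-3,7-dimethyl-10-(propan-2-ylidene)cyclodeca-3,7-dien-1-one | C/C1=C\CC/C(C)=C/CC(=C(C)C)C(=O)C1 | starting material
2 | (10R)-eudesma-4,7(11)-dien-8-one, (8aR)-5,8a-dimethyl-3-(propan-2-ylidene)-3,4,6,7,8,8a-hexahydronaphthalen-2(1H)-one | CC1=C2CC(=C(C)C)C(=O)C[C@@]2(C)CCC1 | intermediate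
3 | dehydrofukinone, (4aR,5S)-4a,5-dimethyl-3-(propan-2-ylidene)-4,4a,5,6,7,8-hexahydronaphthalen-2(3H)-one (eremophila-7(11),9-dien-8-one, 4-Me and 5-Me cis) | C1CCC2=CC(=O)C(=C(C)C)C[C@]2(C)[C@H]1C | intermediate
4 | (4aS,5S)-3-hydroxy-4a,5-dimethyl-5,6,7,8-tetrahydronaphthalen-2(4aH)-one (7-hydroxy-trinoreremophila-6,9-dien-8-one) | C1CCC2=CC(=O)C(O)=C[C@]2(C)[C@H]1C | intermediate
5 | (4aS,5S)-2,3-bis[(tert-butyldimethylsilyl)oxy]-4a,5-dimethyl-4a,5,6,7-tetrahydronaphthalene (7,8-bis-silyloxy 1(10),6,8-triene) | C1CC=C2C=C(O[Si](C)(C)C(C)(C)C)C(O[Si](C)(C)C(C)(C)C)=C[C@]2(C)[C@H]1C | intermediate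
6 | (4aS,5S)-3-[(tert-butyldimethylsilyl)oxy]-4a,5-dimethyl-5,6-dihydronaphthalen-2(4aH)-one (7-O-TBS 1,6,9-trien-8-one) | C1C=CC2=CC(=O)C(O[Si](C)(C)C(C)(C)C)=C[C@]2(C)[C@H]1C | intermediate
7 | (4aS,5R,6R)-3-[(tert-butyldimethylsilyl)oxy]-6-hydroxy-4a,5-dimethyl-5,6-dihydronaphthalen-2(4aH)-one (3α-OH, trans to 4-Me and 5-Me) | O[C@@H]1C=CC2=CC(=O)C(O[Si](C)(C)C(C)(C)C)=C[C@]2(C)[C@H]1C | intermediate
8 | butanal | CCCC=O | starting material
9 | (S)-2-(hydroxymethyl)butanal | CC[C@H](C=O)CO | intermediate
10 | (S)-2-{[(tert-butyldimethylsilyl)oxy]methyl}butanal | CC[C@H](C=O)CO[Si](C)(C)C(C)(C)C | intermediate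
11 | (E)-4-(diethoxyphosphoryl)but-2-enoic acid | CCOP(=O)(OCC)C/C=C/C(=O)O | starting material
12 | (2E,4E,6R)-6-{[(tert-butyldimethylsilyl)oxy]methyl}octa-2,4-dienoic acid | CC[C@H](/C=C/C=C/C(=O)O)CO[Si](C)(C)C(C)(C)C | intermediate
13 | bis-TBS ether of Septeremophilane E (3β-ester of 12 with the 7-O-TBS core; 3S,4R,5S,6′R) | CC[C@H](/C=C/C=C/C(=O)O[C@H]1C=CC2=CC(=O)C(O[Si](C)(C)C(C)(C)C)=C[C@]2(C)[C@H]1C)CO[Si](C)(C)C(C)(C)C | intermediate
14 | Septeremophilane E, (3S,4R,5S)-7-hydroxy-8-oxo-trinoreremophila-1,6,9-trien-3-yl (2E,4E,6R)-6-(hydroxymethyl)octa-2,4-dienoate | CC[C@H](/C=C/C=C/C(=O)O[C@H]1C=CC2=CC(=O)C(O)=C[C@]2(C)[C@H]1C)CO | target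

**Totals**

Total steps: 8 (6 on the core line, 2 for the acid). Longest linear sequence: 6 steps (1, 2, 3, 4, 7, 8, from germacrone).

**Three steps most likely to fail**

Step 1. The one-flask cascade may stop at the eudesmane stage or leak to Δ5 dienes. The fallback sets out from 1 and comes back at 3. The cyclisation is run with the chiral acid alone and eudesmadienone 2 is isolated. mCPBA epoxidises its tetrasubstituted Δ4 bond anti to the angular methyl to give the 4α,5α-epoxide F1. BF3·OEt2 ionises C5–O with antiperiplanar migration of the C10 methyl and loss of H-9, the established epoxide route from eudesmanes to eremophilanes, to give the 4α-hydroxy eremophiladienone F2. Acylation with methyl chlorooxoacetate gives the tertiary methyl oxalate F3, and Bu3SnH/AIBN deoxygenation with hydrogen delivery anti to the 5-methyl gives 3.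

Step 4. The deactivated C1=C2 bond may react slowly, or the oxidant may attack the silyl enol ether. The fallback sets out from 6 and comes back at 7. Soft enolisation (TBSOTf, Et3N), which can only remove an ε-hydrogen from C3, gives the bis-silyl tetraene F4. DMDO at −78 °C oxidises its terminal C2=C3 bond anti to the methyl groups (vinylogous Rubottom oxidation), and collapse of the epoxide with loss of the C8 silyl group on work-up gives 7.

Step 7. The allylic alcohol is hindered, so elimination or incomplete inversion is possible; a wrong C3 outcome of step 4 would also show here. The fallback sets out from 7 and comes back at 13. MnO2 oxidises the allylic alcohol to the ene-dione F5. Luche reduction at −78 °C reduces the more electrophilic C3 carbonyl with hydride delivery anti to the 4,5-methyl groups to give the 3β-alcohol F6; this pair of steps is stereoconvergent, so it also corrects any 3α/3β mixture. Yamaguchi esterification with acid 12, with retention, gives 13.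

**Further compounds**

F1 | step 1 | 4α,5α-epoxyeudesm-7(11)-en-8-one (epoxide of 2, oxygen anti to the angular methyl) | C[C@]12CCC[C@@]3(C)O[C@@]13CC(=C(C)C)C(=O)C2
F2 | step 1 | 4α-hydroxyeremophila-7(11),9-dien-8-one (4-hydroxy-dehydrofukinone, 4β-Me and 5β-Me cis) | C1CCC2=CC(=O)C(=C(C)C)C[C@]2(C)[C@]1(C)O
F3 | step 1 | methyl oxalate of F2 | C1CCC2=CC(=O)C(=C(C)C)C[C@]2(C)[C@]1(C)OC(=O)C(=O)OC
F4 | step 4 | (1S,8aS)-6,7-bis[(tert-butyldimethylsilyl)oxy]-1,8a-dimethyl-1,8a-dihydronaphthalene (bis-silyl tetraene from 6) | C1=CC=C2C=C(O[Si](C)(C)C(C)(C)C)C(O[Si](C)(C)C(C)(C)C)=C[C@]2(C)[C@H]1C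
F5 | step 7 | (4aR,5R)-3-[(tert-butyldimethylsilyl)oxy]-4a,5-dimethyl-4a,5-dihydronaphthalene-2,6-dione (ene-dione) | O=C1C=CC2=CC(=O)C(O[Si](C)(C)C(C)(C)C)=C[C@]2(C)[C@H]1C
F6 | step 7 | (4aS,5R,6S)-3-[(tert-butyldimethylsilyl)oxy]-6-hydroxy-4a,5-dimethyl-5,6-dihydronaphthalen-2(4aH)-one (3β-alcohol, C3 epimer of 7) | O[C@H]1C=CC2=CC(=O)C(O[Si](C)(C)C(C)(C)C)=C[C@]2(C)[C@H]1C
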